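The route rests on adding a C4–C10 bond to ring A in retrosynthesis (drimane numbering). The C3 oxygen stands 1,4 to the methyl-bearing quaternary C10, which is the retron of an acylcyclopropane opened at its tertiary carbon. The precursor is a 1-sulfonylbicyclo[3.1.0]hexan-2-one (five-membered ring C1–C2–C3–C4–C10, cyclopropane C4–C5–C10) with a (Z)-olefinic chain on C5. One Lewis acid step breaks C4–C10, so the five-membered ring takes in C5 and becomes ring A. In the same step olefin carbon C9 attacks C10 with inversion and closes ring B. This sets C9, C10, the trans fusion and the C7=C8 olefin. Asymmetric cyclopropanation supplies the absolute configuration, and scopoletin is attached last.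

Key step: step 7

Remark on numbering: drimane numbering is used for all compounds. Ring A = C1, C2, C3, C4, C5, C10. Ring B = C5 to C10. C11 = the CH2O carbon on C9. α = the face of H5, β = the face of the C10 methyl. The target is (3R,5R,9R,10S): 3α-OH (axial), 5α-H, 9α-CH2OAr, 10β-CH3.
Assumption: the (S,S)-ligand of step 6 is taken to give (1R,5R,6R)-9. If the sense of induction is the opposite, the (R,R)-ligand is used.

Step 1
Reactants: 1 nerol
Product: 2 neryl triisopropylsilyl ether
Conditions: TIPSCl, imidazole, DMF, 0 °C to rt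
Reagents that add atoms: triisopropylsilyl chloride, CC(C)[Si](Cl)(C(C)C)C(C)C
Why: Silyl ether protection of a primary allylic alcohol; the bulky, arene-free TIPS group should survive the dianion, SnCl4 and the electron-transfer step that follow.

Step 2
Reactants: 2 neryl triisopropylsilyl ether
Product: 3 (2E,6Z)-2,6-dimethyl-8-(triisopropylsilyloxy)octa-2,6-dien-1-ol
Conditions: SeO2 (cat.), t-BuOOH, salicylic acid (cat.), CH2Cl2, 0 °C to rt
Reagents that add atoms: tert-butyl hydroperoxide, CC(C)(C)OO
Why: Catalytic SeO2 allylic oxidation (ene reaction, then [2,3]-sigmatropic shift) should attack the more electron-rich terminal olefin at its (E)-methyl group, which fixes the E geometry of the later C5=C10 olefin.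

Step 3
Reactants: 3 (2E,6Z)-2,6-dimethyl-8-(triisopropylsilyloxy)octa-2,6-dien-1-ol
Product: 4 (2E,6Z)-1-bromo-2,6-dimethyl-8-(triisopropylsilyloxy)octa-2,6-diene
Conditions: CBr4, PPh3, CH2Cl2, 0 °C
Reagents that add atoms: carbon tetrabromide, BrC(Br)(Br)Br
Why: The Appel reaction replaces the primary allylic hydroxyl under neutral conditions, without allylic transposition or loss of olefin geometry.

Step 4
Reactants: 4 (2E,6Z)-1-bromo-2,6-dimethyl-8-(triisopropylsilyloxy)octa-2,6-diene; 5 1-(phenylsulfonyl)propan-2-one
Product: 7 (5E,9Z)-5,9-dimethyl-1-(phenylsulfonyl)-11-(triisopropylsilyloxy)undeca-5,9-dien-2-one, via sodium lithium dianion 6 (not isolated)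
Conditions: 5, NaH then n-BuLi, THF, 0 °C; then 4, −78 to 0 °C; aqueous work-up
Reagents that add atoms: none
Why: γ-Alkylation of a β-keto sulfone dianion, in which the more basic terminal carbanion displaces the primary allylic bromide (SN2) and forms C1–C2 while the stabilised C4 anion stays untouched.

Step 5
Reactants: 7 (5E,9Z)-5,9-dimethyl-1-(phenylsulfonyl)-11-(triisopropylsilyloxy)undeca-5,9-dien-2-one
Product: 8 (5E,9Z)-1-diazo-5,9-dimethyl-1-(phenylsulfonyl)-11-(triisopropylsilyloxy)undeca-5,9-dien-2-one
Conditions: 4-acetamidobenzenesulfonyl azide, Et3N, MeCN, 0 °C to rt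
Reagents that add atoms: 4-acetamidobenzenesulfonyl azide, CC(=O)Nc1ccc(cc1)S(=O)(=O)N=[N+]=[N-]
Why: Regitz diazo transfer to the doubly activated methylene between ketone and sulfone.

Step 6
Reactants: 8 (5E,9Z)-1-diazo-5,9-dimethyl-1-(phenylsulfonyl)-11-(triisopropylsilyloxy)undeca-5,9-dien-2-one
Product: 9 (1R,5R,6R)-5-methyl-6-[(3Z)-3-methyl-5-(triisopropylsilyloxy)pent-3-enyl]-1-(phenylsulfonyl)bicyclo[3.1.0]hexan-2-one (side chain exo, cis to the ring methyl)
Conditions: (CuOTf)2·C6H6 (cat.), 2,2'-(propane-2,2-diyl)bis[(4S)-4-isopropyl-4,5-dihydro-1,3-oxazole] (cat.), toluene, rt to 50 °C, slow addition of 8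
Reagents that add atoms: none
Why: Enantioselective intramolecular cyclopropanation of an α-diazo-β-keto sulfone by a copper–bis(oxazoline) carbenoid; the tether selects the near C5=C10 olefin, the stereospecific addition turns the E olefin into the exo chain, and the ligand chooses the olefin face, which sets C4, C5 and C10.

Step 7
Reactants: 9 (1R,5R,6R)-5-methyl-6-[(3Z)-3-methyl-5-(triisopropylsilyloxy)pent-3-enyl]-1-(phenylsulfonyl)bicyclo[3.1.0]hexan-2-one
Product: 10 4a,6-dimethyl-1-(phenylsulfonyl)-5-[(triisopropylsilyloxy)methyl]-3,4,4a,5,8,8a-hexahydronaphthalen-2(1H)-one (trans-fused; 3-oxo, equatorial 4α-SO2Ph, 5α-H, 10β-CH3, 9α-CH2OTIPS, C7=C8 with the methyl on C8)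
Conditions: SnCl4 (1.1 equiv), CH2Cl2, −78 to −40 °C; then water
Reagents that add atoms: none
Why: SnCl4 binds the C3 carbonyl and a sulfonyl oxygen and polarises the cyclopropane, which breaks at the internal C4–C10 bond because only this cleavage puts the positive charge on the tertiary, methyl-bearing C10 (the external C4–C5 bond would leave a secondary cation), so the five-membered ring takes C5 into its perimeter and becomes six-membered ring A with a keto sulfone enolate at C3/C4. The closest known reaction type is olefin participation in the acid-induced opening of acylcyclopropanes of the 5-methyl-6-alkenylbicyclo[3.1.0]hexan-2-one class, the cyclopropane counterpart of an epoxide-initiated cation–olefin bicyclisation. Ring B closes by attack of C9 on C10 from the side opposite to the leaving C4, 6-endo-trig at the olefin and exo-tet at C10. Inversion at C10 combined with the exo chain on C5 places the C10 methyl anti to H5 (trans fusion), and the chair-like closure of the Z olefin puts C11, which is cis to C7 on the olefin, axial on C9 and hence trans to the C10 methyl. The tertiary C8 cation then loses the axial H7 to give the C7=C8 olefin, since H9 is equatorial and badly aligned with the empty orbital, and the enolate is protonated at C4 on work-up, so the step is an isomerisation. The selectivities needed are internal over external bond cleavage, participation over proton loss at C10 and endocyclic termination; they are secured by the C10 methyl, by the three-atom tether that holds C9 behind the breaking bond, and by the axial C11 group.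

Step 8
Reactants: 10 trans-fused 4α-(phenylsulfonyl) 3-ketone
Product: 11 1,4a,6-trimethyl-1-(phenylsulfonyl)-5-[(triisopropylsilyloxy)methyl]-3,4,4a,5,8,8a-hexahydronaphthalen-2(1H)-one (expected 4α-CH3, 4β-SO2Ph)
Conditions: MeI, K2CO3, acetone, rt
Reagents that add atoms: iodomethane, CI
Why: C-alkylation of the stabilised β-keto sulfone anion with a small soft electrophile, expected from the α face away from the C10 methyl; the new C4 centre is erased in step 9.

Step 9
Reactants: 11 4-methyl-4-(phenylsulfonyl) 3-ketone
Product: 13 11-(triisopropylsilyloxy)-9-epi-drim-7-en-3-one (4,4-dimethyl, 5α-H, 9α-CH2OTIPS, 10β-CH3), via lithium enolate 12 (not isolated)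
Conditions: LiC10H8 (lithium naphthalenide, 2.2 equiv), THF, −78 °C; then MeI, DMPU, −78 to 0 °C
Reagents that add atoms: iodomethane, CI
Why: Reductive desulfonylation by electron transfer should give the C3–C4 enolate regiospecifically, and its C-methylation before equilibration (reductive alkylation) completes the gem-dimethyl group at C4 and leaves C2 untouched.

Step 10
Reactants: 13 11-(triisopropylsilyloxy)-9-epi-drim-7-en-3-one
Product: 14 11-(triisopropylsilyloxy)-9-epi-drim-7-en-3α-ol
Conditions: LiBH(s-Bu)3 (L-Selectride), THF, −78 to −20 °C; aqueous work-up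
Reagents that add atoms: none
Why: In a reduction with a bulky trialkylborohydride the axial trajectory is blocked by the axial H1 and H5 on the α face, so hydride should arrive equatorially and give the axial 3α-alcohol (3R).

Step 11
Reactants: 14 11-(triisopropylsilyloxy)-9-epi-drim-7-en-3α-ol
Product: 15 (3R,5R,9R,10S)-9-epi-drim-7-ene-3α,11-diol
Conditions: HF·pyridine, THF, 0 °C to rt
Reagents that add atoms: none
Why: Fluoride-driven cleavage of the Si–O bond, mild enough for the trisubstituted olefin and the axial alcohol.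

Step 12
Reactants: 15 (3R,5R,9R,10S)-9-epi-drim-7-ene-3α,11-diol; 16 scopoletin (7-hydroxy-6-methoxycoumarin)
Product: 17 6-methoxy-7-{[(3R,5R,9R,10S)-3α-hydroxy-9-epi-drim-7-en-11-yl]oxy}coumarin (target)
Conditions: PPh3, DIAD, THF, 0 °C to rt
Reagents that add atoms: none
Why: Mitsunobu etherification, in which only the primary C11 hydroxyl should be activated and displaced by the acidic phenol, because the axial 3-OH next to the quaternary C4 is too hindered; no stereocentre is touched.

Compound list
1 | nerol, (2Z)-3,7-dimethylocta-2,6-dien-1-ol | CC(C)=CCC/C(C)=C\CO | starting material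
2 | neryl triisopropylsilyl ether | CC(C)=CCC/C(C)=C\CO[Si](C(C)C)(C(C)C)C(C)C | intermediate
3 | (2E,6Z)-2,6-dimethyl-8-(triisopropylsilyloxy)octa-2,6-dien-1-ol | OC/C(C)=C/CC/C(C)=C\CO[Si](C(C)C)(C(C)C)C(C)C | intermediate
4 | (2E,6Z)-1-bromo-2,6-dimethyl-8-(triisopropylsilyloxy)octa-2,6-diene | BrC/C(C)=C/CC/C(C)=C\CO[Si](C(C)C)(C(C)C)C(C)C | intermediate
5 | 1-(phenylsulfonyl)propan-2-one | CC(=O)CS(=O)(=O)c1ccccc1 | starting material
6 | sodium lithium dianion of 5 | [Na+].[Li+].[CH2-]C(=O)[CH-]S(=O)(=O)c1ccccc1 | intermediate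
7 | (5E,9Z)-5,9-dimethyl-1-(phenylsulfonyl)-11-(triisopropylsilyloxy)undeca-5,9-dien-2-one | O=C(CS(=O)(=O)c1ccccc1)CC/C(C)=C/CC/C(C)=C\CO[Si](C(C)C)(C(C)C)C(C)C | intermediate
8 | (5E,9Z)-1-diazo-5,9-dimethyl-1-(phenylsulfonyl)-11-(triisopropylsilyloxy)undeca-5,9-dien-2-one | O=C(C(=[N+]=[N-])S(=O)(=O)c1ccccc1)CC/C(C)=C/CC/C(C)=C\CO[Si](C(C)C)(C(C)C)C(C)C | intermediate
9 | (1R,5R,6R)-5-methyl-6-[(3Z)-3-methyl-5-(triisopropylsilyloxy)pent-3-enyl]-1-(phenylsulfonyl)bicyclo[3.1.0]hexan-2-one | O=C1CC[C@]2(C)[C@@H](CC/C(C)=C\CO[Si](C(C)C)(C(C)C)C(C)C)[C@]12S(=O)(=O)c1ccccc1 | intermediate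
10 | trans-fused 3-oxo-4α-(phenylsulfonyl) bicycle, 5α-H, 10β-CH3, 9α-CH2OTIPS, C7=C8 | CC(C)[Si](C(C)C)(C(C)C)OC[C@@H]1C(C)=CC[C@H]2[C@H](S(=O)(=O)c3ccccc3)C(=O)CC[C@]12C | intermediate
11 | 4α-methyl-4β-(phenylsulfonyl) derivative of 10 | CC(C)[Si](C(C)C)(C(C)C)OC[C@@H]1C(C)=CC[C@H]2[C@@](C)(S(=O)(=O)c3ccccc3)C(=O)CC[C@]12C | intermediate
12 | lithium C3–C4 enolate | [Li+].CC(C)[Si](C(C)C)(C(C)C)OC[C@@H]1C(C)=CC[C@H]2C(C)=C([O-])CC[C@]12C | intermediate
13 | 11-(triisopropylsilyloxy)-9-epi-drim-7-en-3-one | CC(C)[Si](C(C)C)(C(C)C)OC[C@@H]1C(C)=CC[C@H]2C(C)(C)C(=O)CC[C@]12C | intermediate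
14 | 11-(triisopropylsilyloxy)-9-epi-drim-7-en-3α-ol | CC(C)[Si](C(C)C)(C(C)C)OC[C@@H]1C(C)=CC[C@H]2C(C)(C)[C@H](O)CC[C@]12C | intermediate
15 | (3R,5R,9R,10S)-9-epi-drim-7-ene-3α,11-diol | OC[C@@H]1C(C)=CC[C@H]2C(C)(C)[C@H](O)CC[C@]12C | intermediate
16 | scopoletin, 7-hydroxy-6-methoxycoumarin | COc1cc2ccc(=O)oc2cc1O | starting material
17 | 6-methoxy-7-{[(3R,5R,9R,10S)-3α-hydroxy-9-epi-drim-7-en-11-yl]oxy}coumarin | COc1cc2ccc(=O)oc2cc1OC[C@@H]1C(C)=CC[C@H]2C(C)(C)[C@H](O)CC[C@]12C | target

Total step count: 12. Longest linear sequence: 12 steps (1 to 17).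

Steps most likely to fail

Step 7. Ionisation at C10 may run ahead of olefin participation, so that proton loss or a hydride shift from C5 ends the reaction at the monocyclic stage. The C8 cation may also lose a proton unselectively, a boat-like closure may erode the C9 configuration, or the silyl ether may be lost. The fallback sets out from 9 and comes back at 10.
- The silyl ether is removed with HF·pyridine to give the allylic alcohol F1.
- F1 is cyclised with FSO3H in 2-nitropropane at −78 °C. In this Brønsted superacid medium the protonated hydroxyl is shielded from ionisation, and the carbonyl-protonated cyclopropane opens and terminates under kinetic control. This gives the hydroxy keto sulfone F2.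
- Silylation of F2 (TIPSCl, imidazole) returns 10.

Step 6. The copper carbenoid may discriminate poorly between the faces of the trisubstituted olefin, or C–H insertion may compete. The fallback sets out from 8 and comes back at 9.
- Rh2(OAc)4 in CH2Cl2 gives the racemic cyclopropane F3 with the same exo relative configuration.
- A Corey–Bakshi–Shibata reduction follows, with about half an equivalent of BH3·SMe2 and the oxazaborolidine enantiomer matched to the unwanted antipode.
- That antipode is turned into the carbinol F4, and unreacted 9 is separated by chromatography (kinetic resolution).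

Step 12. Displacement at the β-branched, axial CH2 may be slow. The alkoxyphosphonium salt could then decay by elimination or by alkylation of the hydrazide. The fallback sets out from 15 and comes back at 17.
- Selective sulfonylation of the primary hydroxyl (MsCl, 2,4,6-collidine, CH2Cl2, −20 °C) gives the primary mesylate F5.
- F5 alkylates the caesium phenoxide of 16 (Cs2CO3, DMF, 60 °C) in a Williamson ether synthesis.

Further compounds
F1 | step 7 | (1R,5R,6R)-6-[(3Z)-5-hydroxy-3-methylpent-3-enyl]-5-methyl-1-(phenylsulfonyl)bicyclo[3.1.0]hexan-2-one | O=C1CC[C@]2(C)[C@@H](CC/C(C)=C\CO)[C@]12S(=O)(=O)c1ccccc1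
F2 | step 7 | 11-hydroxy analogue of 10 (free CH2OH on C9) | OC[C@@H]1C(C)=CC[C@H]2[C@H](S(=O)(=O)c3ccccc3)C(=O)CC[C@]12C
F3 | step 6 | racemic 9 (9 and its mirror image) | O=C1CC[C@]2(C)[C@@H](CC/C(C)=C\CO[Si](C(C)C)(C(C)C)C(C)C)[C@]12S(=O)(=O)c1ccccc1.O=C1CC[C@@]2(C)[C@H](CC/C(C)=C\CO[Si](C(C)C)(C(C)C)C(C)C)[C@@]12S(=O)(=O)c1ccccc1
F4 | step 6 | carbinol from the mirror image of 9, hydroxyl syn to the cyclopropane | O[C@H]1CC[C@@]2(C)[C@H](CC/C(C)=C\CO[Si](C(C)C)(C(C)C)C(C)C)[C@@]12S(=O)(=O)c1ccccc1
F5 | step 12 | 11-O-methanesulfonate of 15 | CS(=O)(=O)OC[C@@H]1C(C)=CC[C@H]2C(C)(C)[C@H](O)CC[C@]12C
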